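Take a one-step world: the coupling partner carries each substrate into its product and cares nothing for hand. The excess of left-handed product over right-handed product is then zero at every moment, and that zero is the origin of my scale.

| flask | left-handed substrate | right-handed substrate | coupling partner | remark | time |
|---|---|---|---|---|---|
| north | 0.29 M | 0.29 M | 1.18 M | run made earlier |  |
| south | 1.2 M | 1.2 M | 1.18 M | run made earlier |  |
| south-east | 0.59 M | 0.59 M | 0.59 M | run made earlier |  |
| dawn | 0.59 M | 0.59 M | 1.18 M |  | 10 min |
| spring | 0.59 M | 0.59 M | 1.18 M |  | 5.0 min |

| run | time / min | left-handed product / % | right-handed product / % | left-handed substrate / % |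
|---|---|---|---|---|
| north | 1.00 | 13.4 | 4.2 | 37.0 |
| north | 1.50 | 19.2 | 7.7 | 32.8 |
| north | 2.50 | 26.1 | 11.3 | 27.2 |
| north | 4.00 | 34.2 | 15.7 | 19.6 |
| north | 8.00 | 47.0 | 22.2 | 12.0 |
| north | 12.0 | 55.2 | 26.5 | 6.9 |
| south | 2.00 | 18.5 | 7.5 | 33.9 |
| south | 4.00 | 24.8 | 10.1 | 28.9 |
| south | 6.00 | 28.8 | 12.5 | 27.6 |
| south | 8.00 | 32.1 | 13.1 | 26.2 |
| south | 10.0 | 32.0 | 13.9 | 25.4 |
| south | 12.0 | 33.2 | 14.1 | 25.8 |
| south-east | 1.00 | 7.0 | 2.0 | 42.9 |
| south-east | 2.00 | 11.2 | 4.8 | 40.0 |
| south-east | 3.00 | 15.0 | 6.0 | 36.1 |
| south-east | 6.00 | 22.1 | 9.2 | 31.8 |
| south-east | 12.0 | 29.1 | 11.9 | 27.9 |

(scatter of a reading: 0.5 percentage points)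

- coupling partner is single-handed; left-handed substrate and right-handed substrate are mirror images of each other, charged as a racemate, each of them at the stated concentration
- steps thought possible: coupling partner + left-handed substrate -> left-handed product; coupling partner + right-handed substrate -> right-handed product; left-handed substrate <-> right-handed substrate; coupling partner <-> dormant form
- an excess is the difference of the two amounts in percent of their sum
- an excess is below zero if the other one leads
- the handed part of coupling partner does not stay in what it makes, so the products of the two hands are mirror images too

1. which one finishes higher in excess of left-handed product over right-handed product in the product ("neither" within 2 percentage points) (dawn / spring / neither)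
2. excess of left-handed product over right-handed product in the product at the end, dawn
3. excess of left-handed product over right-handed product in the product at the end, spring

Now I make the partner single-handed. In the north run the left-handed and right-handed products stand at a ratio of 2.49 at 1.50 min, a reading of the selectivity factor, and that is an excess of 42.8%. With this step alone, the north run has 1.18 M of c(coupling partner), more than the 0.580 M of the two substrates together, so there is enough partner for both hands, and when finished the north run returns to zero.

I add the second process, the interconversion of the substrates. In the north run at 12.0 min, left-handed substrate and left-handed product together hold 62.1%, more than half of what was charged, so material has crossed from the right hand to the left and the return to zero is broken.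

I add the dormant form last. The products of the south run reach 1.14 M against 1.18 M of c(coupling partner) charged, so partner that goes dormant comes back into use.

Dawn and spring are one charge read at 5.0 min and at 10 min, twice the time, so I need only the change of the excess over one doubling of time. The north run has the same c(coupling partner) and half the substrate, and its excess goes from 37.1% at 4.00 min to 35.8% at 8.00 min. I call this change, −1.2 percentage points, the doubling drift. Each of those excesses carries about 1.5 points of scatter, so the drift is a rough reading. Still, I put dawn below spring by about that much, which is less than the margin, and I say neither.

The forecast gives 38% for dawn and 39.5% for spring, hence neither: “Racemisation then holds it near 38%”.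

The simulation gives 37.2% for dawn and 38.3% for spring, so neither, with a gap of −1.1 points against the drift of −1.2 points.

    coupling partner + left-handed substrate → left-handed product (k = 0.00520 M⁻¹ s⁻¹)
    coupling partner + right-handed substrate → right-handed product (k = 0.00190 M⁻¹ s⁻¹)
    left-handed substrate ⇌ right-handed substrate (k = 0.00250 s⁻¹)
    coupling partner ⇌ dormant form (K = 0.190, k = 0.00950 s⁻¹)

Left until 50.0 min, spring stands at 37.9%. The same spring flask read at 80 s lies 1.91 doublings before 5.0 min, so the drift puts it at 40.7%, and it stands at 42.5%.

The data were generated by integration from invented constants; noise was put on by code.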